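**Plan**
1. Numbering: ring O1, C2(=O), C3=C4, C5, C6; side chain C1'=C2', C3', C4'(OAc), C6'(OH), C8'(OH), C10'–Ph. The unit C6(O)–C1'H=C2'H–C3'H2–C4'(O), joining ring carbon C6 to the acetoxy carbon, is an (E)-1,5-anti-pent-2-ene-1,5-diol. This is the direct product of a one-pot double allylboration with a γ-boryl allylborane C3 linchpin.
2. Retrosynthesis: remove the C4' acetyl and the C6'/C8' ketal; open the dihydropyranone ring at O1–C2 to a (Z)-2-ene-1,5-diol; cut C3'–C4' and then C6–C1' to aldehyde 8 (C4'–C10'), linchpin 15 (C1'–C3') and (Z)-aldehyde 4 (C2–C6).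
3. Forward: 4 adds to 15 (C6–C1'); the α-boryl allylboronate 16 formed in the flask adds to 8 (C3'–C4'); the dihydropyranone ring is then closed by oxidative lactonisation, followed by acetylation and ketal hydrolysis.
4. Stereochemistry: C6' and C8' come from the statin acetonide 5; C6 from reagent control by the isopinocampheyl groups; C4' and the (E)-C1'=C2' alkene from chirality transfer out of C1' in a chair transition state; the ring (Z)-alkene from Lindlar semihydrogenation.

Key step: step 9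

Remark: the bulk statin side-chain aldehyde 5 is taken as commercially available; lIpc is the isopinocampheyl group [(1S,2R,3S,5S)-2,6,6-trimethylbicyclo[3.1.1]heptan-3-yl] obtained from (−)-α-pinene.

**Step 1**
Reactants: 1 tert-butyldimethyl(prop-2-yn-1-yloxy)silane
Product: 2 5-[(tert-butyldimethylsilyl)oxy]pent-3-yn-1-ol
Conditions: n-BuLi, THF, −78 °C; oxirane, DMPU, −78 °C → rt
Reagents that add atoms: oxirane C1CO1
Why: The lithium acetylide should open the unsubstituted epoxide by SN2 attack (alkynylation of an epoxide), giving the homopropargylic alcohol that carries ring carbons C2–C6; no stereocentre is formed.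

**Step 2**
Reactants: 2 5-[(tert-butyldimethylsilyl)oxy]pent-3-yn-1-ol
Product: 3 (3Z)-5-[(tert-butyldimethylsilyl)oxy]pent-3-en-1-ol
Conditions: H2 (1 atm), Lindlar catalyst, quinoline, EtOAc, rt
Reagents that add atoms: none
Why: Lindlar semihydrogenation adds H2 syn on the poisoned palladium surface and should stop at the (Z)-alkene, which later becomes the ring C3=C4 bond.

**Step 3**
Reactants: 3 (3Z)-5-[(tert-butyldimethylsilyl)oxy]pent-3-en-1-ol
Product: 4 (3Z)-5-[(tert-butyldimethylsilyl)oxy]pent-3-enal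
Conditions: Dess–Martin periodinane, pyridine, CH2Cl2, 0 °C; used crude at once
Reagents that add atoms: none
Why: Dess–Martin oxidation under buffered, non-enolising conditions should give the β,γ-unsaturated aldehyde without migration of the (Z)-alkene into conjugation.

**Step 4**
Reactants: 5 tert-butyl 2-[(4R,6S)-6-formyl-2,2-dimethyl-1,3-dioxan-4-yl]acetate
Product: 6 tert-butyl 2-[(4R,6S)-2,2-dimethyl-6-[(E)-2-phenylethenyl]-1,3-dioxan-4-yl]acetate
Conditions: diethyl benzylphosphonate, NaH, THF, 0 °C; then 5, 0 °C → rt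
Reagents that add atoms: diethyl benzylphosphonate CCOP(=O)(Cc1ccccc1)OCC
Why: Horner–Wadsworth–Emmons olefination with the preformed phosphonate anion should give the (E)-styrene without epimerising the α-alkoxy aldehyde, as this aldehyde tolerates related semi-stabilised ylides; the alkene geometry is erased in step 5.

**Step 5**
Reactants: 6 tert-butyl 2-[(4R,6S)-2,2-dimethyl-6-[(E)-2-phenylethenyl]-1,3-dioxan-4-yl]acetate
Product: 7 tert-butyl 2-[(4R,6R)-2,2-dimethyl-6-(2-phenylethyl)-1,3-dioxan-4-yl]acetate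
Conditions: H2 (1 atm), 10% Pd/C, Et3N (trace), EtOAc, rt
Reagents that add atoms: none
Why: Heterogeneous hydrogenation should saturate the styrene faster than it cleaves the allylic C–O bond (the amine trace suppresses hydrogenolysis), leaving both ring stereocentres untouched.

**Step 6**
Reactants: 7 tert-butyl 2-[(4R,6R)-2,2-dimethyl-6-(2-phenylethyl)-1,3-dioxan-4-yl]acetate
Product: 8 2-[(4R,6R)-2,2-dimethyl-6-(2-phenylethyl)-1,3-dioxan-4-yl]acetaldehyde
Conditions: DIBAL-H, CH2Cl2, −78 °C; Rochelle salt work-up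
Reagents that add atoms: none
Why: Partial ester reduction with DIBAL-H should stop at the aldehyde because the tetrahedral aluminium hemiacetal, chelated by the β-ring oxygen, survives at −78 °C until the quench.

**Step 7**
Reactants: 9 3-bromoprop-1-yne
Product: 12 5,5-dimethyl-2-(propa-1,2-dien-1-yl)-1,3,2-dioxaborinane, via allenylmagnesium bromide 10 (not isolated), via allenylboronic acid 11 (not isolated)
Conditions: Mg, HgCl2 (cat.), Et2O, 0 °C; B(OMe)3, Et2O, −78 °C; 3 M HCl; then 2,2-dimethylpropane-1,3-diol, MgSO4, Et2O, rt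
Reagents that add atoms: trimethyl borate COB(OC)OC; 2,2-dimethylpropane-1,3-diol CC(C)(CO)CO
Why: Grignard formation and borylation (the propargyl/allenyl Grignard reagent delivers the allenylboron compound to trimethyl borate), then hydrolysis and esterification with the diol, should give the unhindered six-membered allenylboronate.

**Step 8**
Reactants: 13 (1S,5S)-(−)-α-pinene
Product: 14 (+)-diisopinocampheylborane [(lIpc)2BH]
Conditions: BH3·SMe2, THF, 0 °C, then 0 °C, 3 d; crystals washed with Et2O under Ar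
Reagents that add atoms: borane–dimethyl sulfide C[S+](C)[BH3-]
Why: Hydroboration adds B–H syn to the alkene face anti to the gem-dimethyl bridge, and equilibration with excess pinene during crystallisation should upgrade the optical purity of the dialkylborane.

**Step 9**
Reactants: 12 5,5-dimethyl-2-(propa-1,2-dien-1-yl)-1,3,2-dioxaborinane; 14 (+)-diisopinocampheylborane; 4 (3Z)-5-[(tert-butyldimethylsilyl)oxy]pent-3-enal; 8 2-[(4R,6R)-2,2-dimethyl-6-(2-phenylethyl)-1,3-dioxan-4-yl]acetaldehyde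
Product: 18 (2Z,5S,6E,9R)-1-[(tert-butyldimethylsilyl)oxy]-10-[(4S,6R)-2,2-dimethyl-6-(2-phenylethyl)-1,3-dioxan-4-yl]deca-2,6-diene-5,9-diol, via γ-boryl allylborane 15 (not isolated), via α-boryl borinate 16 (not isolated), via bis-boron adduct 17 (not isolated)
Conditions: 12 (1.3 equiv), 14 (1.2 equiv), Et2O, 0 °C, 2 h; 4 (1.2 equiv), −78 °C, 3 h; 8 (1.0 equiv), −78 → 23 °C, 24 h; then pH 7 buffer, MeOH, 30% H2O2, 0 °C → rt
Reagents that add atoms: none
Why: Hydroboration of allenylboronate 12 by 14 gives the (E)-γ-boryl allylborane 15, whose dialkylborane end allylborates 4 at −78 °C through a closed chair transition state on the aldehyde face chosen by the isopinocampheyl groups, setting C6 as S and, because the alkene is E, the anti C1'–B stereocentre of 16. On warming, the less reactive α-substituted allylboronate 16 adds to 8 through a second six-membered chair transition state (B–O–C4'–C3'–C2'–C1') with SE2' transposition, forming C3'–C4' and moving the alkene to C1'=C2'. The closest known reaction type is the one-pot double allylboration of two aldehydes with a γ-boryl allylborane, which gives (E)-1,5-anti-diols. No ring is closed in this step; the six-membered rings are transition states only. C4' (R) is controlled by 1,3-chirality transfer from C1' of 16 with the residue of 8 equatorial, and the E geometry by the equatorial position of the C6-bearing α-substituent, which the unhindered six-membered dioxaborinane permits. The step needs order selectivity (borane end before boronate end, secured by their reactivity gap and the temperature programme), E over Z selectivity, and reagent control over the weak 1,3-induction of the β-alkoxy aldehyde 8, secured by the stereodefined C1'–B centre.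

**Step 10**
Reactants: 18 (2Z,5S,6E,9R)-1-[(tert-butyldimethylsilyl)oxy]-10-[(4S,6R)-2,2-dimethyl-6-(2-phenylethyl)-1,3-dioxan-4-yl]deca-2,6-diene-5,9-diol
Product: 19 (2Z,5S,6E,9R)-10-[(4S,6R)-2,2-dimethyl-6-(2-phenylethyl)-1,3-dioxan-4-yl]deca-2,6-diene-1,5,9-triol
Conditions: TBAF, THF, 0 °C
Reagents that add atoms: none
Why: Fluoride-mediated desilylation should free the primary allylic alcohol while the ketal, both alkenes and all stereocentres remain untouched.

**Step 11**
Reactants: 19 (2Z,5S,6E,9R)-10-[(4S,6R)-2,2-dimethyl-6-(2-phenylethyl)-1,3-dioxan-4-yl]deca-2,6-diene-1,5,9-triol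
Product: 22 (6S)-6-[(1E,4R)-5-[(4S,6R)-2,2-dimethyl-6-(2-phenylethyl)-1,3-dioxan-4-yl]-4-hydroxypent-1-en-1-yl]-5,6-dihydro-2H-pyran-2-one, via (Z)-enal 20 (not isolated), via lactol 21 (not isolated)
Conditions: TEMPO (0.2 equiv), PhI(OAc)2 (2.5 equiv), CH2Cl2, rt
Reagents that add atoms: none
Why: In this TEMPO/PhI(OAc)2 oxidative lactonisation the oxoammonium species oxidises the primary allylic alcohol much faster than the secondary ones, the (Z)-enal is captured by the C6 hydroxyl as the six-membered lactol, and the lactol is oxidised to the lactone, which leaves only the C4' hydroxyl free.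

**Step 12**
Reactants: 22 (6S)-6-[(1E,4R)-5-[(4S,6R)-2,2-dimethyl-6-(2-phenylethyl)-1,3-dioxan-4-yl]-4-hydroxypent-1-en-1-yl]-5,6-dihydro-2H-pyran-2-one
Product: 23 (2R,4E)-1-[(4R,6R)-2,2-dimethyl-6-(2-phenylethyl)-1,3-dioxan-4-yl]-5-[(2S)-6-oxo-3,6-dihydro-2H-pyran-2-yl]pent-4-en-2-yl acetate
Conditions: Ac2O, pyridine, DMAP (cat.), CH2Cl2, 0 °C → rt
Reagents that add atoms: acetic anhydride CC(=O)OC(C)=O
Why: DMAP-catalysed acylation should acetylate the only free hydroxyl (C4') under conditions too mild to open or deconjugate the unsaturated lactone.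

**Step 13**
Reactants: 23 (2R,4E)-1-[(4R,6R)-2,2-dimethyl-6-(2-phenylethyl)-1,3-dioxan-4-yl]-5-[(2S)-6-oxo-3,6-dihydro-2H-pyran-2-yl]pent-4-en-2-yl acetate
Product: 24 (6S)-6-[(1E,4R,6R,8R)-4-acetoxy-6,8-dihydroxy-10-phenyldec-1-en-1-yl]-5,6-dihydro-2H-pyran-2-one
Conditions: AcOH/H2O (4:1), 40 °C
Reagents that add atoms: none
Why: Acid-catalysed ketal hydrolysis in weakly acidic aqueous medium should release the C6'/C8' diol, while acid-catalysed 1,3-acyl migration of the C4' acetate and lactone opening should be slow under these conditions.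

**Compound list**
1 | tert-butyldimethyl(prop-2-yn-1-yloxy)silane | C#CCO[Si](C)(C)C(C)(C)C | starting material
2 | 5-[(tert-butyldimethylsilyl)oxy]pent-3-yn-1-ol | OCCC#CCO[Si](C)(C)C(C)(C)C | intermediate
3 | (3Z)-5-[(tert-butyldimethylsilyl)oxy]pent-3-en-1-ol | OCC/C=C\CO[Si](C)(C)C(C)(C)C | intermediate
4 | (3Z)-5-[(tert-butyldimethylsilyl)oxy]pent-3-enal | O=CC/C=C\CO[Si](C)(C)C(C)(C)C | intermediate
5 | tert-butyl 2-[(4R,6S)-6-formyl-2,2-dimethyl-1,3-dioxan-4-yl]acetate | CC(C)(C)OC(=O)C[C@H]1C[C@@H](C=O)OC(C)(C)O1 | starting material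
6 | tert-butyl 2-[(4R,6S)-2,2-dimethyl-6-[(E)-2-phenylethenyl]-1,3-dioxan-4-yl]acetate | CC(C)(C)OC(=O)C[C@H]1C[C@@H](/C=C/c2ccccc2)OC(C)(C)O1 | intermediate
7 | tert-butyl 2-[(4R,6R)-2,2-dimethyl-6-(2-phenylethyl)-1,3-dioxan-4-yl]acetate | CC(C)(C)OC(=O)C[C@H]1C[C@@H](CCc2ccccc2)OC(C)(C)O1 | intermediate
8 | 2-[(4R,6R)-2,2-dimethyl-6-(2-phenylethyl)-1,3-dioxan-4-yl]acetaldehyde | O=CC[C@H]1C[C@@H](CCc2ccccc2)OC(C)(C)O1 | intermediate
9 | 3-bromoprop-1-yne | C#CCBr | starting material
10 | propa-1,2-dien-1-ylmagnesium bromide (allenylmagnesium bromide) | C=C=C[Mg]Br | intermediate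
11 | propa-1,2-dien-1-ylboronic acid (allenylboronic acid) | C=C=CB(O)O | intermediate
12 | 5,5-dimethyl-2-(propa-1,2-dien-1-yl)-1,3,2-dioxaborinane | C=C=CB1OCC(C)(C)CO1 | intermediate
13 | (1S,5S)-(−)-α-pinene | CC1=CC[C@H]2C[C@@H]1C2(C)C | starting material
14 | (+)-diisopinocampheylborane, (lIpc)2BH | B([C@@H]1[C@@H](C)[C@@H]2C[C@H](C1)C2(C)C)[C@@H]3[C@@H](C)[C@@H]4C[C@H](C3)C4(C)C | intermediate
15 | [(2E)-3-(5,5-dimethyl-1,3,2-dioxaborinan-2-yl)prop-2-en-1-yl]bis(lIpc)borane (γ-boryl allylborane) | CC1(C)COB(/C=C/CB([C@@H]2[C@@H](C)[C@@H]3C[C@H](C2)C3(C)C)[C@@H]4[C@@H](C)[C@@H]5C[C@H](C4)C5(C)C)OC1 | intermediate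
16 | 2-[(3R,4S,6Z)-4-{[bis(lIpc)boryl]oxy}-8-[(tert-butyldimethylsilyl)oxy]octa-1,6-dien-3-yl]-5,5-dimethyl-1,3,2-dioxaborinane (α-boryl borinate) | C=C[C@@H](B1OCC(C)(C)CO1)[C@@H](OB([C@@H]2[C@@H](C)[C@@H]3C[C@H](C2)C3(C)C)[C@@H]4[C@@H](C)[C@@H]5C[C@H](C4)C5(C)C)C/C=C\CO[Si](C)(C)C(C)(C)C | intermediate
17 | bis-boron adduct: diol 18 carrying the bis(lIpc)borinate on the C5 oxygen and the 5,5-dimethyl-1,3,2-dioxaborinan-2-yl borate on the C9 oxygen | CC1(C)COB(O[C@H](C/C=C/[C@@H](OB([C@@H]2[C@@H](C)[C@@H]3C[C@H](C2)C3(C)C)[C@@H]4[C@@H](C)[C@@H]5C[C@H](C4)C5(C)C)C/C=C\CO[Si](C)(C)C(C)(C)C)C[C@H]6C[C@@H](CCc7ccccc7)OC(C)(C)O6)OC1 | intermediate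
18 | (2Z,5S,6E,9R)-1-[(tert-butyldimethylsilyl)oxy]-10-[(4S,6R)-2,2-dimethyl-6-(2-phenylethyl)-1,3-dioxan-4-yl]deca-2,6-diene-5,9-diol | O[C@H](C/C=C/[C@@H](O)C/C=C\CO[Si](C)(C)C(C)(C)C)C[C@H]1C[C@@H](CCc2ccccc2)OC(C)(C)O1 | intermediate
19 | (2Z,5S,6E,9R)-10-[(4S,6R)-2,2-dimethyl-6-(2-phenylethyl)-1,3-dioxan-4-yl]deca-2,6-diene-1,5,9-triol | O[C@H](C/C=C/[C@@H](O)C/C=C\CO)C[C@H]1C[C@@H](CCc2ccccc2)OC(C)(C)O1 | intermediate
20 | (2Z,5S,6E,9R)-10-[(4S,6R)-2,2-dimethyl-6-(2-phenylethyl)-1,3-dioxan-4-yl]-5,9-dihydroxydeca-2,6-dienal | O[C@H](C/C=C/[C@@H](O)C/C=C\C=O)C[C@H]1C[C@@H](CCc2ccccc2)OC(C)(C)O1 | intermediate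
21 | (6S)-6-[(1E,4R)-5-[(4S,6R)-2,2-dimethyl-6-(2-phenylethyl)-1,3-dioxan-4-yl]-4-hydroxypent-1-en-1-yl]-5,6-dihydro-2H-pyran-2-ol (both anomers) | O[C@H](C/C=C/[C@@H]1CC=CC(O)O1)C[C@H]2C[C@@H](CCc3ccccc3)OC(C)(C)O2 | intermediate
22 | (6S)-6-[(1E,4R)-5-[(4S,6R)-2,2-dimethyl-6-(2-phenylethyl)-1,3-dioxan-4-yl]-4-hydroxypent-1-en-1-yl]-5,6-dihydro-2H-pyran-2-one | O[C@H](C/C=C/[C@@H]1CC=CC(=O)O1)C[C@H]2C[C@@H](CCc3ccccc3)OC(C)(C)O2 | intermediate
23 | (2R,4E)-1-[(4R,6R)-2,2-dimethyl-6-(2-phenylethyl)-1,3-dioxan-4-yl]-5-[(2S)-6-oxo-3,6-dihydro-2H-pyran-2-yl]pent-4-en-2-yl acetate | CC(=O)O[C@H](C/C=C/[C@@H]1CC=CC(=O)O1)C[C@H]2C[C@@H](CCc3ccccc3)OC(C)(C)O2 | intermediate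
24 | (6S)-6-[(1E,4R,6R,8R)-4-acetoxy-6,8-dihydroxy-10-phenyldec-1-en-1-yl]-5,6-dihydro-2H-pyran-2-one | CC(=O)O[C@H](C/C=C/[C@@H]1CC=CC(=O)O1)C[C@H](O)C[C@H](O)CCc1ccccc1 | target

**Step count:** 13 steps in total; longest linear sequence 8 steps (steps 1–3 and 9–13, or steps 4–6 and 9–13).

**Steps most likely to fail**

Step 9. The α-substituent of 16 may adopt the axial position in the second allylboration, which would erode E selectivity and chirality transfer. Aldehyde 4 may isomerise into conjugation before it is captured. The two aldehydes may be incorporated in the wrong order if the first allylboration is incomplete. The fallback sets out from 8 and comes back at 23. Brown allylation of 8 with B-allylbis(isopinocampheyl)borane derived from (−)-α-pinene should give the homoallylic alcohol (2R)-1-[(4S,6R)-2,2-dimethyl-6-(2-phenylethyl)-1,3-dioxan-4-yl]pent-4-en-2-ol F1. Acetylation (Ac2O, pyridine, DMAP) gives (2R)-1-[(4R,6R)-2,2-dimethyl-6-(2-phenylethyl)-1,3-dioxan-4-yl]pent-4-en-2-yl acetate F2. In parallel, Brown allylation of acrolein with the enantiomeric reagent from (+)-α-pinene gives (3S)-hexa-1,5-dien-3-ol F3. Acylation with acryloyl chloride gives (3S)-hexa-1,5-dien-3-yl prop-2-enoate F4, and ring-closing metathesis (first-generation Grubbs catalyst, CH2Cl2, 40 °C) gives (6S)-6-ethenyl-5,6-dihydro-2H-pyran-2-one F5. Cross-metathesis of F2 with an excess of F5 (second-generation Hoveyda–Grubbs catalyst, CH2Cl2, 40 °C) should give 23 with the E alkene.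

Step 11. The secondary allylic C6 hydroxyl may be over-oxidised to an enone, or enal 20 may isomerise from Z to E before it is trapped as the lactol, which would stop the ring closure. The fallback sets out from 18 and comes back at 22. Both secondary hydroxyls are silylated (TBSOTf, 2,6-lutidine) to the 5,9-bis-O-TBS ether of 18 F6. The primary allylic silyl ether is cleaved selectively (HF·pyridine, pyridine, THF, 0 °C) to the 5,9-bis-O-TBS ether of 19 F7. MnO2 oxidises only the allylic primary alcohol to the 5,9-bis-O-TBS ether of enal 20 F8, with no free hydroxyl exposed to the oxidant. TBAF then frees both hydroxyls, the C6 hydroxyl closes onto the aldehyde to give lactol 21 (now isolated), and MnO2 oxidises this allylic lactol to 22.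

Step 6. The hindered tert-butyl ester may be over-reduced to the primary alcohol, or the reduction may stall. The fallback sets out from 7 and comes back at 8. Full reduction with LiAlH4 (THF, 0 °C) gives 2-[(4S,6R)-2,2-dimethyl-6-(2-phenylethyl)-1,3-dioxan-4-yl]ethan-1-ol F9, and Swern oxidation returns 8.

**Further compounds**
F1 | step 9 | (2R)-1-[(4S,6R)-2,2-dimethyl-6-(2-phenylethyl)-1,3-dioxan-4-yl]pent-4-en-2-ol | O[C@H](CC=C)C[C@H]1C[C@@H](CCc2ccccc2)OC(C)(C)O1
F2 | step 9 | (2R)-1-[(4R,6R)-2,2-dimethyl-6-(2-phenylethyl)-1,3-dioxan-4-yl]pent-4-en-2-yl acetate | CC(=O)O[C@H](CC=C)C[C@H]1C[C@@H](CCc2ccccc2)OC(C)(C)O1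
F3 | step 9 | (3S)-hexa-1,5-dien-3-ol | C=C[C@@H](O)CC=C
F4 | step 9 | (3S)-hexa-1,5-dien-3-yl prop-2-enoate | C=CC(=O)O[C@H](C=C)CC=C
F5 | step 9 | (6S)-6-ethenyl-5,6-dihydro-2H-pyran-2-one | C=C[C@@H]1CC=CC(=O)O1
F6 | step 11 | 5,9-bis-O-(tert-butyldimethylsilyl) ether of 18 | CC(C)(C)[Si](C)(C)O[C@H](C/C=C/[C@@H](O[Si](C)(C)C(C)(C)C)C/C=C\CO[Si](C)(C)C(C)(C)C)C[C@H]1C[C@@H](CCc2ccccc2)OC(C)(C)O1
F7 | step 11 | 5,9-bis-O-(tert-butyldimethylsilyl) ether of 19 | CC(C)(C)[Si](C)(C)O[C@H](C/C=C/[C@@H](O[Si](C)(C)C(C)(C)C)C/C=C\CO)C[C@H]1C[C@@H](CCc2ccccc2)OC(C)(C)O1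
F8 | step 11 | 5,9-bis-O-(tert-butyldimethylsilyl) ether of enal 20 | CC(C)(C)[Si](C)(C)O[C@H](C/C=C/[C@@H](O[Si](C)(C)C(C)(C)C)C/C=C\C=O)C[C@H]1C[C@@H](CCc2ccccc2)OC(C)(C)O1
F9 | step 6 | 2-[(4S,6R)-2,2-dimethyl-6-(2-phenylethyl)-1,3-dioxan-4-yl]ethan-1-ol | OCC[C@H]1C[C@@H](CCc2ccccc2)OC(C)(C)O1
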